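Heteroxanthin is cut at C11'=C12' into a C25 ylide carrying the 3,5,6-triol ring and a C15 aldehyde carrying ring A'. The plan rests on the C15 aldehyde: in ring A' the tetrasubstituted C5'=C6' alkene conjugated to the C7'≡C8' alkyne is treated as a dehydrated 5'-hydroxy-6',7'-allene. One acid-mediated 1,4-loss of water (C5'–OH, C8'–H) therefore creates the ring alkene and the second alkyne π bond together and erases C5' and the allene axis. The precursor is a C15 allenic tertiary carbinol bearing an E-enal and an acid-stable 3'-silyl ether, obtained by SN2' hydride opening of an alkynyl epoxide; the same epoxy aldehyde feeds the triol ring.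

Key step: step 14

Remarks on the chemistry:
- TBDPS = tert-butyl(diphenyl)silyl, TBDPSO = its ether oxygen; positions in the Why lines use carotenoid numbering (primed atoms belong to the acetylenic half).
- Assumption: in step 12 hydride is delivered from the aluminium-bound oxirane oxygen (syn SN2'), which gives the R allene axis drawn for 17 and 18; the S epimer would react identically in step 14.
- The C4 electrophile that supplies C9' must be E (C8' and C11' trans). Anti hydrohalogenation of a but-2-ynoate gives the Z halide, which would lead to the 9'Z series, so the E enol triflate 14 of ethyl acetoacetate is used.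
- The silyl ether is carried from step 3 to the end because it is inert to the acid of steps 14, 16, 18 and 21; no protecting-group exchange is needed.
- Compounds 20 (E-enriched) and 26 are taken as commercial; all polyene steps are run under argon in dim light.

Step 1
Reactants: 1 ketoisophorone
Product: 2 (6R)-2,2,6-trimethylcyclohexane-1,4-dione
Conditions: ene-reductase OYE2 (Old Yellow Enzyme), NADP+ (cat.), glucose dehydrogenase, D-glucose, phosphate buffer pH 7.0, 30 °C
Reagents that add atoms: none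
Why: Enzymatic asymmetric conjugate reduction of the enedione C=C bond (ene-reductase reduction), in which the flavin hydride is delivered to one face of the methyl-bearing alkene carbon inside the active site and so sets the 6R centre.

Step 2
Reactants: 2 (6R)-2,2,6-trimethylcyclohexane-1,4-dione
Product: 3 (4R,6R)-4-hydroxy-2,2,6-trimethylcyclohexan-1-one
Conditions: LiBH(s-Bu)3, THF, −78 °C; H2O quench; chromatography
Reagents that add atoms: none
Why: Diastereoselective ketone reduction with a bulky hydride: the axial methyl of the gem-dimethyl group blocks axial approach to C4, so equatorial delivery should give the alcohol trans to the C6 methyl (4R), the flanked C1 carbonyl is too hindered to react, and any cis epimer is removed here because it would later become the enantiomer.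

Step 3
Reactants: 3 (4R,6R)-4-hydroxy-2,2,6-trimethylcyclohexan-1-one
Product: 4 (4R,6R)-4-(TBDPSO)-2,2,6-trimethylcyclohexan-1-one
Conditions: TBDPSCl, imidazole, DMAP (cat.), DMF, 40 °C
Reagents that add atoms: tert-butyl(chloro)diphenylsilane, CC(C)(C)[Si](Cl)(c1ccccc1)c1ccccc1
Why: Standard silylation of a secondary alcohol, the tert-butyldiphenylsilyl ether being chosen because it has to survive the acidic steps 14, 16, 18 and 21.

Step 4
Reactants: 4 (4R,6R)-4-(TBDPSO)-2,2,6-trimethylcyclohexan-1-one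
Product: 6 (4R)-4-(TBDPSO)-2,6,6-trimethylcyclohex-1-en-1-yl trifluoromethanesulfonate, via potassium enolate 5 (not isolated)
Conditions: KN(SiMe3)2, THF, −78 °C; then PhNTf2, −78 °C → rt
Reagents that add atoms: N-phenyl-bis(trifluoromethanesulfonimide), O=S(=O)(N(c1ccccc1)S(=O)(=O)C(F)(F)F)C(F)(F)F
Why: Enol triflate formation: the ketone has one enolisable position only, so deprotonation and O-sulfonylation can give nothing but the tetrasubstituted enol triflate, and the C6 stereocentre, no longer needed, disappears.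

Step 5
Reactants: 6 (4R)-4-(TBDPSO)-2,6,6-trimethylcyclohex-1-en-1-yl trifluoromethanesulfonate
Product: 7 methyl (4R)-4-(TBDPSO)-2,6,6-trimethylcyclohex-1-ene-1-carboxylate
Conditions: Pd(OAc)2 (5 mol%), PPh3 (10 mol%), CO (1 atm), MeOH, Et3N, DMF, 60 °C
Reagents that add atoms: carbon monoxide, [C-]#[O+]; methanol, CO
Why: Palladium-catalysed alkoxycarbonylation of a vinyl triflate (oxidative addition, CO insertion, methanolysis) attaches the future C7 carbon to the ring.

Step 6
Reactants: 7 methyl (4R)-4-(TBDPSO)-2,6,6-trimethylcyclohex-1-ene-1-carboxylate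
Product: 8 [(4R)-4-(TBDPSO)-2,6,6-trimethylcyclohex-1-en-1-yl]methanol
Conditions: i-Bu2AlH (2.5 equiv), CH2Cl2, −78 → 0 °C; aq. KNaC4H4O6
Reagents that add atoms: none
Why: 1,2-Reduction of an α,β-unsaturated ester with i-Bu2AlH gives the allylic alcohol that is needed to direct the epoxidation.

Step 7
Reactants: 8 [(4R)-4-(TBDPSO)-2,6,6-trimethylcyclohex-1-en-1-yl]methanol
Product: 9 [(1R,4S,6R)-4-(TBDPSO)-2,2,6-trimethyl-7-oxabicyclo[4.1.0]heptan-1-yl]methanol (oxirane trans to the silyloxy group)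
Conditions: Ti(OiPr)4 (0.2 equiv), D-(−)-diethyl tartrate (0.24 equiv), t-BuOOH, 4 Å MS, CH2Cl2, −20 °C
Reagents that add atoms: tert-butyl hydroperoxide, CC(C)(C)OO
Why: Sharpless asymmetric epoxidation, in which the titanium tartrate complex and not the remote silyloxy centre selects the alkene face, so that the D-(−)-tartrate should deliver oxygen anti to the silyloxy group and set both oxirane carbons (1R,6R) in one event.

Step 8
Reactants: 9 [(1R,4S,6R)-4-(TBDPSO)-2,2,6-trimethyl-7-oxabicyclo[4.1.0]heptan-1-yl]methanol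
Product: 10 (1S,4S,6R)-4-(TBDPSO)-2,2,6-trimethyl-7-oxabicyclo[4.1.0]heptane-1-carbaldehyde
Conditions: Dess–Martin periodinane, NaHCO3, CH2Cl2, 0 °C → rt
Reagents that add atoms: none
Why: Dess–Martin oxidation of a primary alcohol under buffered conditions, the aldehyde having a quaternary α-carbon that cannot enolise or epimerise.

Step 9
Reactants: 10 (1S,4S,6R)-4-(TBDPSO)-2,2,6-trimethyl-7-oxabicyclo[4.1.0]heptane-1-carbaldehyde
Product: 11 (1R,4S,6R)-4-(TBDPSO)-1-ethynyl-2,2,6-trimethyl-7-oxabicyclo[4.1.0]heptane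
Conditions: dimethyl (1-diazo-2-oxopropyl)phosphonate, K2CO3, MeOH, 0 °C → rt
Reagents that add atoms: dimethyl (1-diazo-2-oxopropyl)phosphonate, COP(=O)(OC)C(=[N+]=[N-])C(C)=O
Why: Ohira–Bestmann alkyne homologation (Seyferth–Gilbert type) turns the non-enolisable aldehyde into the terminal alkyne (C7'≡C8') under mild carbonate conditions that leave the oxirane and the silyl ether intact.

Step 10
Reactants: 12 ethyl acetoacetate
Product: 14 ethyl (2E)-3-(trifluoromethanesulfonyloxy)but-2-enoate, via tetramethylammonium enolate 13 (not isolated)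
Conditions: aq. Me4NOH, hexane, 5 °C; then Tf2O
Reagents that add atoms: trifluoromethanesulfonic anhydride, O=S(=O)(OS(=O)(=O)C(F)(F)F)C(F)(F)F
Why: Stereoselective enol triflation of a β-keto ester: with the non-chelating tetramethylammonium counter-ion the enolate adopts the extended geometry and O-sulfonylation should give the E triflate, which fixes the later C9'=C10' geometry.

Step 11
Reactants: 11 (1R,4S,6R)-4-(TBDPSO)-1-ethynyl-2,2,6-trimethyl-7-oxabicyclo[4.1.0]heptane; 14 ethyl (2E)-3-(trifluoromethanesulfonyloxy)but-2-enoate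
Product: 15 ethyl (2E)-5-[(1R,4S,6R)-4-(TBDPSO)-2,2,6-trimethyl-7-oxabicyclo[4.1.0]heptan-1-yl]-3-methylpent-2-en-4-ynoate
Conditions: PdCl2(PPh3)2 (5 mol%), CuI (10 mol%), Et3N, THF, rt
Reagents that add atoms: none
Why: Sonogashira coupling of a terminal alkyne with a vinyl triflate forms the C8'–C9' bond with retention of the alkene geometry, a tertiary amine being used so that no amine adds to the β-position of the enoate.

Step 12
Reactants: 15 ethyl (2E)-5-[(1R,4S,6R)-4-(TBDPSO)-2,2,6-trimethyl-7-oxabicyclo[4.1.0]heptan-1-yl]-3-methylpent-2-en-4-ynoate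
Product: 17 (2E)-5-[(2R,4S)-2-hydroxy-4-(TBDPSO)-2,6,6-trimethylcyclohexylidene]-3-methylpenta-2,4-dien-1-ol (allene axis R; carotenoid 3S,5R,6R), via epoxy enynol 16 (not isolated)
Conditions: i-Bu2AlH (5 equiv), CH2Cl2, −78 → 0 °C; aq. KNaC4H4O6
Reagents that add atoms: none
Why: Ester reduction followed by SN2' reduction of the alkynyl oxirane (propargylic epoxide to allenol) by i-Bu2AlH: hydride enters at C8', the C6'–O bond leaves, the C5' oxygen stays as the tertiary alcohol, and the axis formed need not be controlled because step 14 erases it.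

Step 13
Reactants: 17 (2E)-5-[(2R,4S)-2-hydroxy-4-(TBDPSO)-2,6,6-trimethylcyclohexylidene]-3-methylpenta-2,4-dien-1-ol
Product: 18 (2E)-5-[(2R,4S)-2-hydroxy-4-(TBDPSO)-2,6,6-trimethylcyclohexylidene]-3-methylpenta-2,4-dienal (allene axis R; carotenoid 3S,5R,6R)
Conditions: MnO2, CH2Cl2, rt
Reagents that add atoms: none
Why: Allylic oxidation with MnO2 touches only the primary allylic alcohol and leaves the tertiary allenic carbinol alone.

Step 14
Reactants: 18 (2E)-5-[(2R,4S)-2-hydroxy-4-(TBDPSO)-2,6,6-trimethylcyclohexylidene]-3-methylpenta-2,4-dienal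
Product: 19 (2E)-5-[(4R)-4-(TBDPSO)-2,6,6-trimethylcyclohex-1-en-1-yl]-3-methylpent-2-en-4-ynal
Conditions: p-TsOH·H2O (10 mol%), toluene, 40 °C
Reagents that add atoms: none
Why: Acid turns the tertiary C5' hydroxyl into a leaving group, and ionisation gives an allyl-type cation whose charge is shared by C5' and the sp carbon C7' through overlap with the C6'=C7' π bond; this π system is perpendicular to the C7'=C8' π bond that is conjugated with the aldehyde, so the electron-poor enal neither ionises nor takes part in the cation. Because H8' sits in the nodal plane of the C7'=C8' π bond and therefore eclipses the vacant C7' orbital, its removal by the sulfonate completes both new π bonds at once, C5'=C6' in ring A' and the in-plane component of C7'≡C8', a net 1,4-elimination of water of the E1 type. The closest known reaction type is the acid-promoted dehydration of 5-hydroxy-6,7-allenic megastigmanes and of allenic carotenoid end groups to 5-en-7-ynes. No ring is closed and no stereocentre is created: C5' and the allene axis disappear, so the epimeric composition of 18 does not matter, and C3' and the 9'E bond are not involved. The selectivity needed is proton loss from C8' and not from C4' or the C5' methyl group; the vinylallenes from those paths can be reprotonated to the same cation under the equilibrating conditions, whereas the fully conjugated ene-yne-enal cannot, so it should accumulate as the thermodynamic product, and the acid-stable silyl ether and the catalytic anhydrous acid keep C3' and the enal intact.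

Step 15
Reactants: 10 (1S,4S,6R)-4-(TBDPSO)-2,2,6-trimethyl-7-oxabicyclo[4.1.0]heptane-1-carbaldehyde; 20 triethyl 3-methyl-4-phosphonocrotonate
Product: 22 ethyl (2E,4E)-5-[(1S,4S,6R)-4-(TBDPSO)-2,2,6-trimethyl-7-oxabicyclo[4.1.0]heptan-1-yl]-3-methylpenta-2,4-dienoate, via lithiated phosphonate 21 (not isolated)
Conditions: LiN(SiMe3)2, THF, −78 °C; then 10, −78 → 0 °C
Reagents that add atoms: none
Why: Horner–Wadsworth–Emmons olefination of the non-enolisable epoxy aldehyde with a stabilised allylic phosphonate anion should give the E C7=C8 bond, the 9E geometry being carried by the reagent and any 9Z isomer being removed by chromatography.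

Step 16
Reactants: 22 ethyl (2E,4E)-5-[(1S,4S,6R)-4-(TBDPSO)-2,2,6-trimethyl-7-oxabicyclo[4.1.0]heptan-1-yl]-3-methylpenta-2,4-dienoate
Product: 23 ethyl (2E,4E)-5-[(1R,2R,4S)-1,2-dihydroxy-2,6,6-trimethyl-4-(TBDPSO)cyclohexyl]-3-methylpenta-2,4-dienoate
Conditions: HClO4 (aq., cat.), THF/H2O, 0 °C → rt
Reagents that add atoms: water, O
Why: Acid-catalysed hydrolysis of a vinyl epoxide by trans-diaxial (Fürst–Plattner) opening: with the bulky 3-silyloxy group equatorial only attack of water at the allylic C6 from the face opposite the oxirane oxygen leads to a chair, so C6 is inverted to R, C5 keeps its oxygen (R), and the 5,6-trans diol with 6-OH cis to the 3-oxygen results, while the ester-deactivated diene disfavours full ionisation.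

Step 17
Reactants: 23 ethyl (2E,4E)-5-[(1R,2R,4S)-1,2-dihydroxy-2,6,6-trimethyl-4-(TBDPSO)cyclohexyl]-3-methylpenta-2,4-dienoate
Product: 24 (2E,4E)-5-[(1R,2R,4S)-1,2-dihydroxy-2,6,6-trimethyl-4-(TBDPSO)cyclohexyl]-3-methylpenta-2,4-dien-1-ol
Conditions: i-Bu2AlH (4 equiv), CH2Cl2, −78 → 0 °C; aq. KNaC4H4O6
Reagents that add atoms: none
Why: 1,2-Reduction of the dienoate to the dienol with i-Bu2AlH, the two tertiary hydroxyls being merely deprotonated by the excess reagent.

Step 18
Reactants: 24 (2E,4E)-5-[(1R,2R,4S)-1,2-dihydroxy-2,6,6-trimethyl-4-(TBDPSO)cyclohexyl]-3-methylpenta-2,4-dien-1-ol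
Product: 25 [(2E,4E)-5-[(1R,2R,4S)-1,2-dihydroxy-2,6,6-trimethyl-4-(TBDPSO)cyclohexyl]-3-methylpenta-2,4-dien-1-yl]triphenylphosphonium bromide
Conditions: PPh3·HBr, MeOH, rt
Reagents that add atoms: triphenylphosphine hydrobromide, [Br-].c1ccc(cc1)[PH+](c1ccccc1)c1ccccc1
Why: Conversion of an allylic alcohol into its phosphonium salt with PPh3·HBr: ionisation occurs at the primary dienylic position and the phosphine is captured at the unhindered C11 terminus, while the tertiary C6 hydroxyl is deactivated by the neighbouring C5 oxygen.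

Step 19
Reactants: 25 C15 phosphonium bromide; 26 (2E,4E,6E)-2,7-dimethylocta-2,4,6-trienedial
Product: 28 (2E,4E,6E,8E,10E,12E)-13-[(1R,2R,4S)-1,2-dihydroxy-2,6,6-trimethyl-4-(TBDPSO)cyclohexyl]-2,7,11-trimethyltrideca-2,4,6,8,10,12-hexaenal, via C15 ylide 27 (not isolated)
Conditions: NaOMe, MeOH/CH2Cl2, 0 °C → rt (26 in threefold excess); then heptane/EtOAc, 70 °C
Reagents that add atoms: none
Why: Wittig olefination of the C15 ylide with an excess of the symmetrical C10 dialdehyde should stop at mono-condensation and form C11=C12, the hindered 11Z isomer being converted to 11E on heating.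

Step 20
Reactants: 28 C25 aldehyde
Product: 29 (2E,4E,6E,8E,10E,12E)-13-[(1R,2R,4S)-1,2-dihydroxy-2,6,6-trimethyl-4-(TBDPSO)cyclohexyl]-2,7,11-trimethyltrideca-2,4,6,8,10,12-hexaen-1-ol
Conditions: NaBH4, MeOH/THF, 0 °C
Reagents that add atoms: none
Why: Chemoselective 1,2-reduction of the polyenal with NaBH4 gives the primary polyenylic alcohol.

Step 21
Reactants: 29 C25 alcohol
Product: 30 [(2E,4E,6E,8E,10E,12E)-13-[(1R,2R,4S)-1,2-dihydroxy-2,6,6-trimethyl-4-(TBDPSO)cyclohexyl]-2,7,11-trimethyltrideca-2,4,6,8,10,12-hexaen-1-yl]triphenylphosphonium bromide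
Conditions: PPh3·HBr, CH2Cl2/MeOH, 0 °C → rt, dark
Reagents that add atoms: triphenylphosphine hydrobromide, [Br-].c1ccc(cc1)[PH+](c1ccccc1)c1ccccc1
Why: Phosphonium salt formation with PPh3·HBr through the delocalised polyenyl cation, which the phosphine captures at the unhindered C12' terminus in the manner of the classical retinyl salt preparation.

Step 22
Reactants: 30 C25 phosphonium bromide; 19 (2E)-5-[(4R)-4-(TBDPSO)-2,6,6-trimethylcyclohex-1-en-1-yl]-3-methylpent-2-en-4-ynal
Product: 32 3,3'-di-O-TBDPS-heteroxanthin, via C25 ylide 31 (not isolated)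
Conditions: NaOMe, MeOH/CH2Cl2, 0 °C → rt, dark; then heptane/EtOAc, 70 °C
Reagents that add atoms: none
Why: Wittig olefination forms C11'=C12', and because the acetylenic C15 unit reacts as the aldehyde and never as an allylic ylide the 9'E bond beside the alkyne cannot scramble, while the hindered 11'Z isomer is converted to E on heating.

Step 23
Reactants: 32 3,3'-di-O-TBDPS-heteroxanthin
Product: 33 heteroxanthin
Conditions: Bu4NF, THF, rt, argon, dark
Reagents that add atoms: none
Why: Fluoride-mediated cleavage of both silyl ethers (desilylation) under non-acidic conditions that the polyene, the enyne and the tertiary allylic diol should tolerate.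

Compound list
1 | ketoisophorone (2,6,6-trimethylcyclohex-2-ene-1,4-dione) | CC1=CC(=O)CC(C)(C)C1=O | starting material
2 | (6R)-2,2,6-trimethylcyclohexane-1,4-dione | O=C1C(C)(C)CC(=O)C[C@H]1C | intermediate
3 | (4R,6R)-4-hydroxy-2,2,6-trimethylcyclohexan-1-one | O=C1C(C)(C)C[C@H](O)C[C@H]1C | intermediate
4 | (4R,6R)-4-(TBDPSO)-2,2,6-trimethylcyclohexan-1-one | O=C1C(C)(C)C[C@H](O[Si](c2ccccc2)(c2ccccc2)C(C)(C)C)C[C@H]1C | intermediate
5 | potassium (4R)-4-(TBDPSO)-2,6,6-trimethylcyclohex-1-en-1-olate (formed in the flask) | CC1=C([O-])C(C)(C)C[C@H](O[Si](c2ccccc2)(c2ccccc2)C(C)(C)C)C1.[K+] | intermediate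
6 | (4R)-4-(TBDPSO)-2,6,6-trimethylcyclohex-1-en-1-yl trifluoromethanesulfonate | CC1=C(OS(=O)(=O)C(F)(F)F)C(C)(C)C[C@H](O[Si](c2ccccc2)(c2ccccc2)C(C)(C)C)C1 | intermediate
7 | methyl (4R)-4-(TBDPSO)-2,6,6-trimethylcyclohex-1-ene-1-carboxylate | CC1=C(C(=O)OC)C(C)(C)C[C@H](O[Si](c2ccccc2)(c2ccccc2)C(C)(C)C)C1 | intermediate
8 | [(4R)-4-(TBDPSO)-2,6,6-trimethylcyclohex-1-en-1-yl]methanol | CC1=C(CO)C(C)(C)C[C@H](O[Si](c2ccccc2)(c2ccccc2)C(C)(C)C)C1 | intermediate
9 | [(1R,4S,6R)-4-(TBDPSO)-2,2,6-trimethyl-7-oxabicyclo[4.1.0]heptan-1-yl]methanol | OC[C@]12C(C)(C)C[C@H](O[Si](c3ccccc3)(c3ccccc3)C(C)(C)C)C[C@@]1(C)O2 | intermediate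
10 | (1S,4S,6R)-4-(TBDPSO)-2,2,6-trimethyl-7-oxabicyclo[4.1.0]heptane-1-carbaldehyde | O=C[C@]12C(C)(C)C[C@H](O[Si](c3ccccc3)(c3ccccc3)C(C)(C)C)C[C@@]1(C)O2 | intermediate
11 | (1R,4S,6R)-4-(TBDPSO)-1-ethynyl-2,2,6-trimethyl-7-oxabicyclo[4.1.0]heptane | C#C[C@]12C(C)(C)C[C@H](O[Si](c3ccccc3)(c3ccccc3)C(C)(C)C)C[C@@]1(C)O2 | intermediate
12 | ethyl acetoacetate | CCOC(=O)CC(C)=O | starting material
13 | tetramethylammonium (E)-enolate of ethyl acetoacetate (formed in the flask) | CCOC(=O)/C=C(C)/[O-].C[N+](C)(C)C | intermediate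
14 | ethyl (2E)-3-(trifluoromethanesulfonyloxy)but-2-enoate | CCOC(=O)/C=C(C)/OS(=O)(=O)C(F)(F)F | intermediate
15 | ethyl (2E)-5-[(1R,4S,6R)-4-(TBDPSO)-2,2,6-trimethyl-7-oxabicyclo[4.1.0]heptan-1-yl]-3-methylpent-2-en-4-ynoate | CCOC(=O)/C=C(C)/C#C[C@]12C(C)(C)C[C@H](O[Si](c3ccccc3)(c3ccccc3)C(C)(C)C)C[C@@]1(C)O2 | intermediate
16 | (2E)-5-[(1R,4S,6R)-4-(TBDPSO)-2,2,6-trimethyl-7-oxabicyclo[4.1.0]heptan-1-yl]-3-methylpent-2-en-4-yn-1-ol (formed in the flask as its aluminium alkoxide) | OC/C=C(C)/C#C[C@]12C(C)(C)C[C@H](O[Si](c3ccccc3)(c3ccccc3)C(C)(C)C)C[C@@]1(C)O2 | intermediate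
17 | (2E)-5-[(2R,4S)-2-hydroxy-4-(TBDPSO)-2,6,6-trimethylcyclohexylidene]-3-methylpenta-2,4-dien-1-ol, allene axis R (carotenoid 3S,5R,6R) | OC/C=C(C)/C([H])=[C@@]=C1C(C)(C)C[C@H](O[Si](c2ccccc2)(c2ccccc2)C(C)(C)C)C[C@@]1(C)O | intermediate
18 | (2E)-5-[(2R,4S)-2-hydroxy-4-(TBDPSO)-2,6,6-trimethylcyclohexylidene]-3-methylpenta-2,4-dienal, allene axis R (carotenoid 3S,5R,6R); C15 allenic hydroxy aldehyde | O=C/C=C(C)/C([H])=[C@@]=C1C(C)(C)C[C@H](O[Si](c2ccccc2)(c2ccccc2)C(C)(C)C)C[C@@]1(C)O | intermediate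
19 | (2E)-5-[(4R)-4-(TBDPSO)-2,6,6-trimethylcyclohex-1-en-1-yl]-3-methylpent-2-en-4-ynal; C15 acetylenic aldehyde | CC1=C(C#C/C(C)=C/C=O)C(C)(C)C[C@H](O[Si](c2ccccc2)(c2ccccc2)C(C)(C)C)C1 | intermediate
20 | triethyl 3-methyl-4-phosphonocrotonate, ethyl (2E)-4-(diethoxyphosphoryl)-3-methylbut-2-enoate | CCOC(=O)/C=C(C)/CP(=O)(OCC)OCC | starting material
21 | lithium salt of the α-phosphoryl carbanion of 20 (formed in the flask) | [Li+].CCOC(=O)/C=C(C)/[CH-]P(=O)(OCC)OCC | intermediate
22 | ethyl (2E,4E)-5-[(1S,4S,6R)-4-(TBDPSO)-2,2,6-trimethyl-7-oxabicyclo[4.1.0]heptan-1-yl]-3-methylpenta-2,4-dienoate | CCOC(=O)/C=C(C)/C=C/[C@]12C(C)(C)C[C@H](O[Si](c3ccccc3)(c3ccccc3)C(C)(C)C)C[C@@]1(C)O2 | intermediate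
23 | ethyl (2E,4E)-5-[(1R,2R,4S)-1,2-dihydroxy-2,6,6-trimethyl-4-(TBDPSO)cyclohexyl]-3-methylpenta-2,4-dienoate | CCOC(=O)/C=C(C)/C=C/[C@@]1(O)C(C)(C)C[C@H](O[Si](c2ccccc2)(c2ccccc2)C(C)(C)C)C[C@@]1(C)O | intermediate
24 | (2E,4E)-5-[(1R,2R,4S)-1,2-dihydroxy-2,6,6-trimethyl-4-(TBDPSO)cyclohexyl]-3-methylpenta-2,4-dien-1-ol | OC/C=C(C)/C=C/[C@@]1(O)C(C)(C)C[C@H](O[Si](c2ccccc2)(c2ccccc2)C(C)(C)C)C[C@@]1(C)O | intermediate
25 | [(2E,4E)-5-[(1R,2R,4S)-1,2-dihydroxy-2,6,6-trimethyl-4-(TBDPSO)cyclohexyl]-3-methylpenta-2,4-dien-1-yl]triphenylphosphonium bromide | [Br-].c1ccc(cc1)[P+](c1ccccc1)(c1ccccc1)C/C=C(C)/C=C/[C@@]1(O)C(C)(C)C[C@H](O[Si](c2ccccc2)(c2ccccc2)C(C)(C)C)C[C@@]1(C)O | intermediate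
26 | (2E,4E,6E)-2,7-dimethylocta-2,4,6-trienedial (C10 dialdehyde) | O=C/C(C)=C/C=C/C=C(C)/C=O | starting material
27 | ylide of 25 (formed in the flask) | c1ccc(cc1)[P+](c1ccccc1)(c1ccccc1)[CH-]/C=C(C)/C=C/[C@@]1(O)C(C)(C)C[C@H](O[Si](c2ccccc2)(c2ccccc2)C(C)(C)C)C[C@@]1(C)O | intermediate
28 | (2E,4E,6E,8E,10E,12E)-13-[(1R,2R,4S)-1,2-dihydroxy-2,6,6-trimethyl-4-(TBDPSO)cyclohexyl]-2,7,11-trimethyltrideca-2,4,6,8,10,12-hexaenal (C25 aldehyde) | O=C/C(C)=C/C=C/C=C(C)/C=C/C=C(C)/C=C/[C@@]1(O)C(C)(C)C[C@H](O[Si](c2ccccc2)(c2ccccc2)C(C)(C)C)C[C@@]1(C)O | intermediate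
29 | (2E,4E,6E,8E,10E,12E)-13-[(1R,2R,4S)-1,2-dihydroxy-2,6,6-trimethyl-4-(TBDPSO)cyclohexyl]-2,7,11-trimethyltrideca-2,4,6,8,10,12-hexaen-1-ol (C25 alcohol) | OC/C(C)=C/C=C/C=C(C)/C=C/C=C(C)/C=C/[C@@]1(O)C(C)(C)C[C@H](O[Si](c2ccccc2)(c2ccccc2)C(C)(C)C)C[C@@]1(C)O | intermediate
30 | triphenylphosphonium bromide of 29 (P on C12'; C25 phosphonium bromide) | [Br-].c1ccc(cc1)[P+](c1ccccc1)(c1ccccc1)C/C(C)=C/C=C/C=C(C)/C=C/C=C(C)/C=C/[C@@]1(O)C(C)(C)C[C@H](O[Si](c2ccccc2)(c2ccccc2)C(C)(C)C)C[C@@]1(C)O | intermediate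
31 | ylide of 30 (formed in the flask) | c1ccc(cc1)[P+](c1ccccc1)(c1ccccc1)[CH-]/C(C)=C/C=C/C=C(C)/C=C/C=C(C)/C=C/[C@@]1(O)C(C)(C)C[C@H](O[Si](c2ccccc2)(c2ccccc2)C(C)(C)C)C[C@@]1(C)O | intermediate
32 | 3,3'-di-O-TBDPS-heteroxanthin, (3S,5R,6R,3'R)-3,3'-bis(TBDPSO)-7',8'-didehydro-5,6-dihydro-β,β-carotene-5,6-diol | CC1=C(C#C/C(C)=C/C=C/C(C)=C/C=C/C=C(C)/C=C/C=C(C)/C=C/[C@@]2(O)C(C)(C)C[C@H](O[Si](c3ccccc3)(c3ccccc3)C(C)(C)C)C[C@@]2(C)O)C(C)(C)C[C@H](O[Si](c3ccccc3)(c3ccccc3)C(C)(C)C)C1 | intermediate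
33 | heteroxanthin, (3S,5R,6R,3'R)-7',8'-didehydro-5,6-dihydro-β,β-carotene-3,5,6,3'-tetrol (all-E) | CC1=C(C#C/C(C)=C/C=C/C(C)=C/C=C/C=C(C)/C=C/C=C(C)/C=C/[C@@]2(O)C(C)(C)C[C@H](O)C[C@@]2(C)O)C(C)(C)C[C@H](O)C1 | target

Total step count: 23. Longest linear sequence: 17 steps (steps 1–8, 15–23); the acetylenic branch (steps 9, 11–14) and step 10 are convergent.

Steps most likely to fail

Step 14. The cation may lose a proton from C4' or from the C5' methyl group faster than the vinylallenes so formed are returned to the cation, and prolonged acid contact may then isomerise the E-enal or oligomerise the vinylallenes. The fallback sets out from 6 and returns at 19. Commercial (2E)-3-methylpent-2-en-4-yn-1-ol is oxidised with MnO2 to (2E)-3-methylpent-2-en-4-ynal F1. Enol triflate 6 is then coupled with F1 under Sonogashira conditions (PdCl2(PPh3)2, CuI, Et3N, THF), which forms the C6'–C7' bond on the intact ring alkene and gives 19 without an allene.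

Step 16. Partial SN1 ionisation at C6 may let water enter from the oxirane face, which loses the trans relationship, or the cation may collapse to a 5,8-furanoid ether or a ring-contracted ketone. The fallback sets out from 9 and returns at 23, and it enforces the inversion at C6 with a tether. Epoxy alcohol 9 is treated with phenyl isocyanate to give [(1R,4S,6R)-4-(TBDPSO)-2,2,6-trimethyl-7-oxabicyclo[4.1.0]heptan-1-yl]methyl N-phenylcarbamate F2. BF3·OEt2 at low temperature lets the carbamate carbonyl oxygen open the oxirane at C6 in a 5-exo intramolecular SN2 process, and aqueous acid work-up of the iminocarbonate gives the spiro cyclic carbonate (5S,6R,8S)-8-(TBDPSO)-6-hydroxy-6,10,10-trimethyl-1,3-dioxaspiro[4.5]decan-2-one F3. Methanolysis (K2CO3, MeOH) gives (1S,2R,4S)-4-(TBDPSO)-1-(hydroxymethyl)-2,6,6-trimethylcyclohexane-1,2-diol F4. TEMPO with PhI(OAc)2 oxidises only the primary alcohol to (1R,2R,4S)-4-(TBDPSO)-1,2-dihydroxy-2,6,6-trimethylcyclohexane-1-carbaldehyde F5. Horner–Wadsworth–Emmons olefination of F5 with the anion 21 of phosphonate 20 gives 23.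

Step 21. HBr may ionise the tertiary allylic C6 carbinol, or the long polyenyl cation may isomerise or decompose before the phosphine captures it. The fallback sets out from 19, uses 28 and returns at 32, and it reverses the polarity of the last coupling so that steps 20 and 21 are not needed. Aldehyde 19 is reduced (NaBH4) to (2E)-5-[(4R)-4-(TBDPSO)-2,6,6-trimethylcyclohex-1-en-1-yl]-3-methylpent-2-en-4-yn-1-ol F6. This is converted with CBr4 and PPh3 into (2E)-1-bromo-5-[(4R)-4-(TBDPSO)-2,6,6-trimethylcyclohex-1-en-1-yl]-3-methylpent-2-en-4-yne F7 and quaternised with PBu3 to tributyl[(2E)-5-[(4R)-4-(TBDPSO)-2,6,6-trimethylcyclohex-1-en-1-yl]-3-methylpent-2-en-4-yn-1-yl]phosphonium bromide F8. The ylide of F8 (NaOMe, MeOH/CH2Cl2) is condensed with the C25 aldehyde 28 to give 32. A trialkylphosphonium ylide is chosen because it is less delocalised than the triphenyl analogue and should condense before the C9'=C10' geometry can equilibrate.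

Further compounds
F1 | step 14 | (2E)-3-methylpent-2-en-4-ynal | C#C/C(C)=C/C=O
F2 | step 16 | [(1R,4S,6R)-4-(TBDPSO)-2,2,6-trimethyl-7-oxabicyclo[4.1.0]heptan-1-yl]methyl N-phenylcarbamate | O=C(Nc1ccccc1)OC[C@]12C(C)(C)C[C@H](O[Si](c3ccccc3)(c3ccccc3)C(C)(C)C)C[C@@]1(C)O2
F3 | step 16 | (5S,6R,8S)-8-(TBDPSO)-6-hydroxy-6,10,10-trimethyl-1,3-dioxaspiro[4.5]decan-2-one | O=C1OC[C@@]2(O1)C(C)(C)C[C@H](O[Si](c3ccccc3)(c3ccccc3)C(C)(C)C)C[C@@]2(C)O
F4 | step 16 | (1S,2R,4S)-4-(TBDPSO)-1-(hydroxymethyl)-2,6,6-trimethylcyclohexane-1,2-diol | OC[C@@]1(O)C(C)(C)C[C@H](O[Si](c2ccccc2)(c2ccccc2)C(C)(C)C)C[C@@]1(C)O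
F5 | step 16 | (1R,2R,4S)-4-(TBDPSO)-1,2-dihydroxy-2,6,6-trimethylcyclohexane-1-carbaldehyde | O=C[C@@]1(O)C(C)(C)C[C@H](O[Si](c2ccccc2)(c2ccccc2)C(C)(C)C)C[C@@]1(C)O
F6 | step 21 | (2E)-5-[(4R)-4-(TBDPSO)-2,6,6-trimethylcyclohex-1-en-1-yl]-3-methylpent-2-en-4-yn-1-ol | CC1=C(C#C/C(C)=C/CO)C(C)(C)C[C@H](O[Si](c2ccccc2)(c2ccccc2)C(C)(C)C)C1
F7 | step 21 | (2E)-1-bromo-5-[(4R)-4-(TBDPSO)-2,6,6-trimethylcyclohex-1-en-1-yl]-3-methylpent-2-en-4-yne | CC1=C(C#C/C(C)=C/CBr)C(C)(C)C[C@H](O[Si](c2ccccc2)(c2ccccc2)C(C)(C)C)C1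
F8 | step 21 | tributyl[(2E)-5-[(4R)-4-(TBDPSO)-2,6,6-trimethylcyclohex-1-en-1-yl]-3-methylpent-2-en-4-yn-1-yl]phosphonium bromide | CC1=C(C#C/C(C)=C/C[P+](CCCC)(CCCC)CCCC)C(C)(C)C[C@H](O[Si](c2ccccc2)(c2ccccc2)C(C)(C)C)C1.[Br-]
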